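The target is a flat 2,3-diarylbenzofuran. Ring A (the benzo ring) bears OH at C4 and CHO at C6, ring B (4-hydroxyphenyl) sits on C2, and ring C (3,5-dihydroxyphenyl) sits on C3.
Enabling feature: C3a and C7a are neighbouring carbons of ring A, the first bonded to C3 and the second to O1. C3 (with ring C), C2 (with ring B) and O1 are the α-carbon, the carbonyl carbon and the oxygen of a single deoxybenzoin enolate.
Retrosynthesis: four O–CH3 bonds and a C6 nitrile mask the phenols and the aldehyde. C3–C3a and O1–C7a are then cut together to a 1-bromo-2-iodoarene and the deoxybenzoin, which is itself cut at the CH2–ring C bond.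
Forward: ring A is dressed by bromination and iodo-dediazoniation of an aniline, and rings B and C are joined by ketone α-arylation. The furan ring (the only ring built) closes in one palladium-catalysed operation, and nitrile reduction and demethylation finish the route.
The nitrile is chosen for C6 because it activates the para C–I bond, ignores carbonate and enolate, and reaches the aldehyde in one reduction.
Stereochemistry: none to set. The target has no stereocentre, and the single sp3 methine that appears in passing is racemic and becomes sp2 on furan formation.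

Key step: step 4

Assumption: benzofuran numbering (O1, C2, C3, C3a, C4 to C7, C7a) is used throughout, and the three starting materials are taken to be catalogue chemicals.

Step 1
Reactants: 1 4-amino-3-methoxybenzonitrile
Product: 2 4-amino-3-bromo-5-methoxybenzonitrile
Conditions: NBS (1.05 equiv), MeCN, 0 °C to rt
Reagents that add atoms: N-bromosuccinimide, O=C1CCC(=O)N1Br
Why: Electrophilic aromatic bromination should be governed by the amino group, the strongest donor on the ring, whose para position is occupied by the nitrile and whose only free ortho position is C5, so one monobromide is expected.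

Step 2
Reactants: 2 4-amino-3-bromo-5-methoxybenzonitrile
Product: 4 3-bromo-4-iodo-5-methoxybenzonitrile, via arenediazonium tosylate 3 (not isolated)
Conditions: p-TsOH·H2O (3 equiv), NaNO2 (2 equiv), KI (2.5 equiv), MeCN/H2O, 10 °C to rt
Reagents that add atoms: potassium iodide, [K+].[I-]; sodium nitrite, [Na+].[O-]N=O (outer nitrogen of 3 only); p-toluenesulfonic acid, Cc1ccc(cc1)S(=O)(=O)O (counter-ion of 3 only)
Why: This is a Sandmeyer-type iodo-dediazoniation in which nitrous acid generated from NaNO2 and p-TsOH in acetonitrile diazotises even this weakly basic, doubly ortho-substituted aniline, and iodide reduces the diazonium ion and captures the aryl radical without copper, leaving nitrile, bromide and ether untouched.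

Step 3
Reactants: 5 1-(4-methoxyphenyl)ethanone (4'-methoxyacetophenone); 6 1-bromo-3,5-dimethoxybenzene
Product: 7 2-(3,5-dimethoxyphenyl)-1-(4-methoxyphenyl)ethanone
Conditions: Pd2(dba)3 (1.5 mol %), rac-BINAP (3.6 mol %), NaOt-Bu (2.2 equiv), 5 (1.3 equiv), THF, 70 °C; then aq NH4Cl
Reagents that add atoms: none
Why: Palladium-catalysed α-arylation of a methyl ketone enolate with an aryl bromide (oxidative addition, enolate binding, C–C reductive elimination) is standard for acetophenones, and the chelating bisphosphine together with a small excess of 5 should hold the reaction at monoarylation.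

Step 4
Reactants: 4 3-bromo-4-iodo-5-methoxybenzonitrile; 7 2-(3,5-dimethoxyphenyl)-1-(4-methoxyphenyl)ethanone
Product: 9 3-(3,5-dimethoxyphenyl)-4-methoxy-2-(4-methoxyphenyl)benzofuran-6-carbonitrile, via α-aryl ketone 8 (not isolated)
Conditions: Pd2(dba)3 (5 mol %), Xantphos (12 mol %), Cs2CO3 (3 equiv), 7 (1.1 equiv), degassed toluene, 110 °C
Reagents that add atoms: none
Why: Zerovalent palladium should insert first into the C–I bond of 4, which is weaker than C–Br and lies para to the nitrile; the caesium enolate of 7 then replaces iodide on divalent palladium, and reductive elimination from the C-bound enolate forges C3–C3a to give ketone 8. The methine of 8 is flanked by two aryl groups (one a cyanoarene) and a carbonyl group, so Cs2CO3 re-enolises it readily, and the two enolate geometries interconvert through the ketone so that the one holding oxygen cis to ring A is continuously drained. The furan ring, the only ring formed, closes by intramolecular enolate O-arylation: oxidative addition at C–Br, displacement of bromide by the enolate oxygen to give a six-membered oxapalladacycle, and C–O reductive elimination that makes O1–C7a and contracts the metallacycle to the five-membered ring. The closest known reaction type is the palladium-catalysed domino C-arylation/O-arylation of benzyl aryl ketones and cyclic ketones with 1,2-dihaloarenes to benzofurans, in which wide-bite-angle bisphosphines such as Xantphos speed both reductive eliminations. The selectivity required is regiochemical (carbon at the methoxy-flanked C3a, oxygen at C7a) and is secured by the iodide/bromide reactivity gap reinforced by the para nitrile, while a second intermolecular C-arylation is outpaced by the intramolecular ring closure. No stereocentre is created in 9, since the racemic methine of 8 becomes the sp2 carbon C3.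

Step 5
Reactants: 9 3-(3,5-dimethoxyphenyl)-4-methoxy-2-(4-methoxyphenyl)benzofuran-6-carbonitrile
Product: 11 3-(3,5-dimethoxyphenyl)-4-methoxy-2-(4-methoxyphenyl)benzofuran-6-carbaldehyde, via N-diisobutylaluminio aldimine 10 (not isolated)
Conditions: i-Bu2AlH (1.5 equiv), CH2Cl2, −78 °C to 0 °C; then 1 M aq HCl, rt
Reagents that add atoms: water, O (carbonyl oxygen of 11); diisobutylaluminium hydride, CC(C)C[AlH]CC(C)C (aluminium residue of 10 only)
Why: Partial reduction of an aryl nitrile with i-Bu2AlH stops at the aluminium aldimine 10 because that species resists a second hydride transfer at low temperature, and acidic hydrolysis then releases the aldehyde while the aryl methyl ethers and the benzofuran are inert.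

Step 6
Reactants: 11 3-(3,5-dimethoxyphenyl)-4-methoxy-2-(4-methoxyphenyl)benzofuran-6-carbaldehyde
Product: 12 3-(3,5-dihydroxyphenyl)-4-hydroxy-2-(4-hydroxyphenyl)benzofuran-6-carbaldehyde (target)
Conditions: BBr3 (8 equiv), CH2Cl2 (dilute), −78 °C to rt; then ice-water
Reagents that add atoms: none
Why: Boron tribromide ether cleavage (coordination to each ether oxygen, then SN2 attack of bromide on the methyl group) should free all four phenols, the formyl group being merely complexed by an extra equivalent of Lewis acid and regenerated on aqueous quench, with cold, dilute conditions to suppress condensation with the electron-rich rings.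

Compound list
1 | 4-amino-3-methoxybenzonitrile | N#Cc1ccc(N)c(OC)c1 | starting material
2 | 4-amino-3-bromo-5-methoxybenzonitrile | N#Cc1cc(Br)c(N)c(OC)c1 | intermediate
3 | 2-bromo-4-cyano-6-methoxybenzenediazonium p-toluenesulfonate (not isolated) | N#Cc1cc(Br)c([N+]#N)c(OC)c1.Cc1ccc(cc1)S(=O)(=O)[O-] | intermediate
4 | 3-bromo-4-iodo-5-methoxybenzonitrile | N#Cc1cc(Br)c(I)c(OC)c1 | intermediate
5 | 1-(4-methoxyphenyl)ethanone | COc1ccc(cc1)C(C)=O | starting material
6 | 1-bromo-3,5-dimethoxybenzene | COc1cc(Br)cc(OC)c1 | starting material
7 | 2-(3,5-dimethoxyphenyl)-1-(4-methoxyphenyl)ethanone | COc1ccc(cc1)C(=O)Cc1cc(OC)cc(OC)c1 | intermediate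
8 | 3-bromo-4-[1-(3,5-dimethoxyphenyl)-2-(4-methoxyphenyl)-2-oxoethyl]-5-methoxybenzonitrile (racemic, not isolated) | N#Cc1cc(Br)c(C(c2cc(OC)cc(OC)c2)C(=O)c2ccc(OC)cc2)c(OC)c1 | intermediate
9 | 3-(3,5-dimethoxyphenyl)-4-methoxy-2-(4-methoxyphenyl)benzofuran-6-carbonitrile | N#Cc1cc(OC)c2c(-c3cc(OC)cc(OC)c3)c(-c3ccc(OC)cc3)oc2c1 | intermediate
10 | N-diisobutylaluminio aldimine of 11 (not isolated) | CC(C)C[Al](CC(C)C)N=Cc1cc(OC)c2c(-c3cc(OC)cc(OC)c3)c(-c3ccc(OC)cc3)oc2c1 | intermediate
11 | 3-(3,5-dimethoxyphenyl)-4-methoxy-2-(4-methoxyphenyl)benzofuran-6-carbaldehyde | O=Cc1cc(OC)c2c(-c3cc(OC)cc(OC)c3)c(-c3ccc(OC)cc3)oc2c1 | intermediate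
12 | 3-(3,5-dihydroxyphenyl)-4-hydroxy-2-(4-hydroxyphenyl)benzofuran-6-carbaldehyde | O=Cc1cc(O)c2c(-c3cc(O)cc(O)c3)c(-c3ccc(O)cc3)oc2c1 | target

Total step count: 6. Longest linear sequence: 5 steps (steps 1, 2, 4, 5 and 6); step 3 is a one-step convergent branch.

Steps most likely to fail

Step 4. The arylpalladium iodide carries two ortho substituents and must capture a hindered secondary enolate. Enolate binding may therefore be slow, and protodehalogenation or erosion of the iodide/bromide discrimination could overtake C–C bond formation.
- The fallback sets out from 4 and returns at 9, building the furan from an alkyne instead of an enolate.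
- Sonogashira coupling of 4 at the iodide with 1-ethynyl-4-methoxybenzene (PdCl2(PPh3)2, CuI, Et3N, THF, rt to 50 °C) would give 3-bromo-5-methoxy-4-[(4-methoxyphenyl)ethynyl]benzonitrile F1.
- Electrophilic iodocyclisation of this 2-alkynylanisole (I2, CH2Cl2, rt) lets the methoxy oxygen attack the activated alkyne with loss of its methyl group. This would give 4-bromo-3-iodo-2-(4-methoxyphenyl)benzofuran-6-carbonitrile F2.
- Suzuki–Miyaura coupling at the more reactive C3 iodide with (3,5-dimethoxyphenyl)boronic acid (Pd(PPh3)4, K2CO3, dioxane/H2O, 80 °C) would give 4-bromo-3-(3,5-dimethoxyphenyl)-2-(4-methoxyphenyl)benzofuran-6-carbonitrile F3.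
- Palladium-catalysed C–O coupling with methanol (Pd2(dba)3, t-BuBrettPhos, Cs2CO3, MeOH, toluene, 80 °C) would turn the C4 bromide into the methyl ether 9.
- In this detour the methoxy oxygen of 4 becomes O1 and the brominated carbon becomes C4. Ring A of 4 differs across its C1–C4 axis only in Br versus OMe, so the same 9 results.

Step 6. Four ether cleavages need long exposure to a strong Lewis acid. During that time the activated formyl group may condense in Friedel–Crafts fashion with the emerging resorcinol and phenol rings or be brominated at the formyl carbon, and the cleavage may also stop short of completion.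
- The fallback sets out from 9 and returns at 12, removing the methyl groups before the aldehyde exists.
- BBr3 in CH2Cl2 on nitrile 9, whose cyano group only binds the Lewis acid reversibly, would give 3-(3,5-dihydroxyphenyl)-4-hydroxy-2-(4-hydroxyphenyl)benzofuran-6-carbonitrile F4.
- Silylation (TBSCl, imidazole, DMF, rt) would give the tetrakis(tert-butyldimethylsilyl) ether of the nitrile F5.
- i-Bu2AlH (CH2Cl2, −78 °C) would give the silylated N-diisobutylaluminio aldimine F6, which cold dilute aq HCl would hydrolyse to the tetrakis(tert-butyldimethylsilyl) ether of the aldehyde F7.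
- Fluoride-mediated desilylation (Et3N·3HF, THF, rt) would release 12 under nearly neutral conditions.

Step 3. The product enolate is more acidic than that of 5 and may be arylated a second time, and the methyl ketone may self-condense under the alkoxide base.
- The fallback sets out from 6 and returns at 7, installing the carbonyl group by alkyne hydration.
- Sonogashira coupling of 6 with 1-ethynyl-4-methoxybenzene (PdCl2(PPh3)2, CuI, Et3N, 80 °C) would give 1,3-dimethoxy-5-[(4-methoxyphenyl)ethynyl]benzene F8.
- Acid-mediated hydration (p-TsOH·H2O, EtOH, reflux) should protonate the alkyne carbon next to ring C, because the resulting vinyl cation is stabilised by the para-methoxy group of ring B. Water then adds next to ring B and tautomerisation gives 7.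

Further compounds
F1 | step 4 | 3-bromo-5-methoxy-4-[(4-methoxyphenyl)ethynyl]benzonitrile | N#Cc1cc(Br)c(C#Cc2ccc(OC)cc2)c(OC)c1
F2 | step 4 | 4-bromo-3-iodo-2-(4-methoxyphenyl)benzofuran-6-carbonitrile | N#Cc1cc(Br)c2c(I)c(-c3ccc(OC)cc3)oc2c1
F3 | step 4 | 4-bromo-3-(3,5-dimethoxyphenyl)-2-(4-methoxyphenyl)benzofuran-6-carbonitrile | N#Cc1cc(Br)c2c(-c3cc(OC)cc(OC)c3)c(-c3ccc(OC)cc3)oc2c1
F4 | step 6 | 3-(3,5-dihydroxyphenyl)-4-hydroxy-2-(4-hydroxyphenyl)benzofuran-6-carbonitrile | N#Cc1cc(O)c2c(-c3cc(O)cc(O)c3)c(-c3ccc(O)cc3)oc2c1
F5 | step 6 | tetrakis(tert-butyldimethylsilyl) ether of the nitrile | N#Cc1cc(O[Si](C)(C)C(C)(C)C)c2c(-c3cc(O[Si](C)(C)C(C)(C)C)cc(O[Si](C)(C)C(C)(C)C)c3)c(-c3ccc(O[Si](C)(C)C(C)(C)C)cc3)oc2c1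
F6 | step 6 | silylated N-diisobutylaluminio aldimine | CC(C)C[Al](CC(C)C)N=Cc1cc(O[Si](C)(C)C(C)(C)C)c2c(-c3cc(O[Si](C)(C)C(C)(C)C)cc(O[Si](C)(C)C(C)(C)C)c3)c(-c3ccc(O[Si](C)(C)C(C)(C)C)cc3)oc2c1
F7 | step 6 | tetrakis(tert-butyldimethylsilyl) ether of the aldehyde | O=Cc1cc(O[Si](C)(C)C(C)(C)C)c2c(-c3cc(O[Si](C)(C)C(C)(C)C)cc(O[Si](C)(C)C(C)(C)C)c3)c(-c3ccc(O[Si](C)(C)C(C)(C)C)cc3)oc2c1
F8 | step 3 | 1,3-dimethoxy-5-[(4-methoxyphenyl)ethynyl]benzene | COc1ccc(cc1)C#Cc1cc(OC)cc(OC)c1
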